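**Compound numbers used throughout**

1 = 1-bromooctadecane; 2 = triphenylphosphine; 3 = octadecyltriphenylphosphonium bromide; 4 = 1H-pyrrole-2,5-dicarbaldehyde; 5 = octadecylidenetriphenylphosphorane; 6 = sodium 2,5-diformylpyrrol-1-ide; 7 = sodium 2-formyl-5-[(Z)-nonadec-1-en-1-yl]pyrrol-1-ide; 8 = (Z)-5-(nonadec-1-en-1-yl)-1H-pyrrole-2-carbaldehyde; 9 = 5-nonadecyl-1H-pyrrole-2-carbaldehyde (target).

## Analysis of the target

The target 9 is a 2,5-disubstituted 1H-pyrrole. N1 is unsubstituted, C2 carries a formyl group, C3 and C4 are CH positions, and C5 carries an unbranched saturated chain C1'–C19'. There is no stereocentre and no stereogenic double bond, so the problem is one of constitution only. The sensitive elements are the acidic N–H, the electron-rich ring (acid-induced oligomerisation, oxidation) and the formyl group. Because it is conjugated with N1 through the ring, the formyl group behaves as a vinylogous formamide: it is less electrophilic and less easily reduced than an ordinary aromatic aldehyde, yet it still condenses with hydrazine-type nucleophiles. The difficulties are to place the chain and the formyl group on the two different α-carbons, to attach exactly one long chain, and to keep waxy, lipophilic products separable from reagent residues. The feature on which the plan rests is that C2 and C5 each bear exactly one exocyclic carbon, the formyl carbon on C2 and C1' on C5. If C1' is taken back to the aldehyde oxidation level, the two α-substituents become identical and the ring precursor is the C2v-symmetric dialdehyde 4, in which the 2,5-relationship is already built in.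

## Retrosynthetic reasoning

**9 ⇒ 8.** The C1'–C2' single bond of 9 is taken back to the C1'=C2' double bond of 8. No skeletal bond is cut, but the alkene is the retron of a carbonyl olefination and puts the construction site next to the ring, where a formyl carbon can serve as C1'. The forward reaction must saturate an alkene conjugated with the ring while sparing the formyl group and the aromatic ring. The amide-like character of the formyl group makes mild catalytic hydrogenation suitable. Reducing agents that are also carbonyl nucleophiles are excluded. The alkene geometry of 8 is erased here and therefore does not matter.

**8 ⇒ 4 + 5.** The C1'=C2' bond is cut, with C1' becoming a formyl carbon on the ring fragment and C2'–C19' becoming the C18 ylide 5. This cut is preferred over C5–C1' or C2–CHO because it alone turns the ring fragment into the symmetric, ready-made dialdehyde 4. Cutting next to the ring on either side would need a metallated or acylated pyrrole, a C19 electrophile and further redox steps. What is gained is that the ring, the 2,5-pattern and the surviving formyl group are all present before any bond is made. The forward reaction must olefinate exactly one of two equivalent formyl groups. This is arranged by running it on the N-anion 6: once one formyl group has reacted, the anion 7 concentrates its charge in the remaining formyl group, which is thereby deactivated towards a second ylide.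

**5 ⇒ 3 ⇒ 1 + 2.** The ylide 5 is traced to its phosphonium salt 3, and the C–P bond of 3 is cut to the primary bromide 1 and the phosphine 2. Both are bulk chemicals, and the quaternisation is a simple substitution at a primary carbon. The forward sequence only has to give a dry, stoichiometrically reliable salt so that exactly one equivalent of ylide reaches 6.

## Alternatives that were turned down

**Alternative 1:** The ring is disconnected at C3=C4 by ring-closing metathesis. The precursor is the acyclic secondary amine methyl 2-{[(E)-1-phenyldocos-1-en-3-yl]amino}but-3-enoate, used as its 4-methylbenzenesulfonate salt A1.
- Forward key step: second-generation Grubbs catalyst would join the vinyl group on the ester-bearing carbon to the styryl group on the chain-bearing carbon, expel the phenyl-substituted terminus as a small alkene, and close the ring to methyl cis-5-nonadecyl-2,5-dihydro-1H-pyrrole-2-carboxylate A2. Dehydrogenation (DDQ or MnO2) to methyl 5-nonadecyl-1H-pyrrole-2-carboxylate A3 and a reduction–oxidation sequence on the ester would follow.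
- For: five-ring closure by metathesis is fast, and protonation of nitrogen keeps the amine from deactivating the ruthenium carbene. The substituents sit on the carbons flanking nitrogen by construction, so there is no mono/bis problem; on positional and chemoselective certainty this route is stronger than the chosen one.
- Against: A1 is itself a multistep target, since a vinylglycine ester that isomerises easily to the conjugated dehydroamino ester must be N-alkylated with a C22 allylic fragment. Two stereocentres are made only to be erased on aromatisation, and three more operations follow ring closure before the formyl group exists.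
- Comparison: building the heterocycle is unnecessary for an achiral aromatic target whose ring can be bought. The chosen route needs three steps and has the aldehyde oxidation level in place from the start.

**Alternative 2:** The N1–C5 bond is disconnected, giving the open-chain dienyl azide ethyl (2Z,4E)-2-azidotetracosa-2,4-dienoate A4.
- Forward key step: with ZnI2 or Rh2(O2CC3F7)4 at ambient temperature the azide would lose N2, the nitrogen on C2 would bond to the chain-bearing diene terminus, and a hydrogen shift would give ethyl 5-nonadecyl-1H-pyrrole-2-carboxylate A5.
- For: the cyclisation is mild, gives the aromatic ring directly and releases only N2. The 2,5-pattern is dictated by the connectivity of A4, so no statistical selectivity is involved; on this point the alternative is at least as strong as the chosen route.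
- Against: A4 needs a base-mediated condensation of ethyl azidoacetate A6 with (E)-docos-2-enal A7. A7 is not an article of commerce and needs its own two-carbon homologation of a C20 aldehyde. The condensation of A6 with aliphatic enals is capricious because the azide decomposes under base, and azides must be handled in quantity. A5 is at the wrong oxidation level, so ester reduction and re-oxidation add two steps.
- Comparison: at least five steps against three. The chosen route avoids azide chemistry and redox corrections, at the price of having to control mono-olefination.

**Alternative 3:** Two ring bonds, C2–C3 and C4–C5, are disconnected in a [3+2] sense, and N1=C5 is traced to an imine. The components are icosanal A8, glycine methyl ester A9 and (E)-1,2-bis(phenylsulfonyl)ethene A10 as an acetylene equivalent.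
- Forward key step: with AgOAc and triethylamine, A8 and A9 would condense to the imine, whose N-metallated azomethine ylide would add across A10 to give methyl 2,5-cis-5-nonadecyl-3,4-trans-bis(phenylsulfonyl)pyrrolidine-2-carboxylate A11. Twofold base-induced loss of sulfinate would aromatise the ring to A3, and the ester would then have to be converted into the aldehyde.
- For: it is the most convergent option, joining three simple components in one operation with an unambiguous substitution pattern. In convergence and cost of inputs it is stronger than the chosen route, whose dialdehyde is a comparatively expensive building block.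
- Against: the imine derives from an enolisable aliphatic aldehyde, so imine–enamine tautomerisation and aldol-type self-condensation compete with ylide formation far more than for aryl imines. Four stereocentres are set and destroyed, two equivalents of sulfinate are wasted, and the ester-to-aldehyde adjustment is again needed, giving at least four steps.
- Comparison: the chosen route is shorter and has no stereochemical or oxidation-state detour.

Key step: step 2

Remark on the chemistry: 1, 2 and 4 are taken as purchasable; the Z descriptor of 7 and 8 denotes the expected major isomer, and either alkene geometry leads to 9.

## Route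

**Step 1**
Reactants: 1 1-bromooctadecane; 2 triphenylphosphine
Product: 3 octadecyltriphenylphosphonium bromide
Conditions: PPh3 (1.05 equiv), MeCN, reflux, 48 h; trituration with Et2O; dried in vacuo
Reagents that add atoms: none
Why: SN2 quaternisation of a primary alkyl bromide by the phosphine (phosphonium salt formation); neither partner has another reactive site, and trituration removes excess phosphine from the salt.

**Step 2**
Reactants: 3 octadecyltriphenylphosphonium bromide; 4 1H-pyrrole-2,5-dicarbaldehyde
Product: 8 (Z)-5-(nonadec-1-en-1-yl)-1H-pyrrole-2-carbaldehyde, via octadecylidenetriphenylphosphorane 5 (not isolated), via sodium 2,5-diformylpyrrol-1-ide 6 (not isolated), via sodium 2-formyl-5-[(Z)-nonadec-1-en-1-yl]pyrrol-1-ide 7 (not isolated)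
Conditions: 3 (1.0 equiv), NaN(SiMe3)2 (0.98 equiv), THF, –78 → 0 °C; separately 4 (1.1 equiv), NaH (1.1 equiv), THF/DMPU, 0 °C; ylide solution added dropwise to the pyrrolide at –78 °C, then → rt; aq NH4Cl
Reagents that add atoms: none
Why: Wittig olefination on a pre-formed N-anion: NaN(SiMe3)2 converts 3 into the non-stabilised ylide 5, and NaH converts 4 into the sodium pyrrolide 6 beforehand, so that the acidic N–H cannot protonate the ylide and no nucleophilic amide base meets a formyl group. Ylide 5 adds to one formyl group of 6 by [2+2] cycloaddition to an oxaphosphetane, whose cycloreversion gives the C1'=C2' bond of anion 7 and Ph3P=O; the kinetically controlled, lithium-free addition should favour the Z alkene, and any E isomer converges on the same product in step 3. The closest known reaction type is the Wittig olefination of N-sodio pyrrole-2-carbaldehydes with alkylidenephosphoranes, combined with the mono-olefination of symmetrical aromatic dialdehydes under ylide-limiting conditions. No ring is closed and no stereocentre is formed. The selectivity required is mono- over bis-olefination: in 6 the ring charge is spread over two formyl groups, whereas in 7 it is concentrated in the one that is left and reinforced by the donor alkenyl group, so 7 should be a markedly poorer electrophile than 6. Ylide as the limiting reagent and its slow addition to an excess of 6 at low temperature add a kinetic margin to this electronic bias. Because 4 is C2v-symmetric the two formyl groups are equivalent, so either site of attack gives the same 2,5-disubstituted product. Aqueous NH4Cl protonates 7 to 8, which should be separable by chromatography from polar recovered 4, from Ph3P=O and from any non-polar doubly olefinated material.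

**Step 3**
Reactants: 8 (Z)-5-(nonadec-1-en-1-yl)-1H-pyrrole-2-carbaldehyde
Product: 9 5-nonadecyl-1H-pyrrole-2-carbaldehyde
Conditions: H2 (1 atm), Pd/C (10% palladium on carbon), EtOAc, rt
Reagents that add atoms: none
Why: Heterogeneous catalytic hydrogenation of a 1,2-disubstituted alkene; the formyl group, deactivated as a vinylogous formamide, and the aromatic pyrrole ring should not be reduced at ambient pressure and temperature in a neutral solvent. Diimide generated from sulfonyl hydrazides is deliberately not used, because the hydrazide would condense with the formyl group.

## Compound list

1 | 1-bromooctadecane | CCCCCCCCCCCCCCCCCCBr | starting material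
2 | triphenylphosphine | c1ccc(cc1)P(c1ccccc1)c1ccccc1 | starting material
3 | octadecyltriphenylphosphonium bromide | CCCCCCCCCCCCCCCCCC[P+](c1ccccc1)(c1ccccc1)c1ccccc1.[Br-] | intermediate
4 | 1H-pyrrole-2,5-dicarbaldehyde | O=Cc1ccc(C=O)[nH]1 | starting material
5 | octadecylidenetriphenylphosphorane | CCCCCCCCCCCCCCCCCC=P(c1ccccc1)(c1ccccc1)c1ccccc1 | intermediate (not isolated)
6 | sodium 2,5-diformylpyrrol-1-ide | O=Cc1ccc(C=O)[n-]1.[Na+] | intermediate (not isolated)
7 | sodium 2-formyl-5-[(Z)-nonadec-1-en-1-yl]pyrrol-1-ide | CCCCCCCCCCCCCCCCC/C=C\c1ccc(C=O)[n-]1.[Na+] | intermediate (not isolated)
8 | (Z)-5-(nonadec-1-en-1-yl)-1H-pyrrole-2-carbaldehyde | CCCCCCCCCCCCCCCCC/C=C\c1ccc(C=O)[nH]1 | intermediate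
9 | 5-nonadecyl-1H-pyrrole-2-carbaldehyde | CCCCCCCCCCCCCCCCCCCc1ccc(C=O)[nH]1 | target

## Step count and least certain steps

Total step count: 3. Longest linear sequence: 3 steps (1 → 3 → 8 → 9); 4 enters in step 2.

**Step 2 (key step).** The most likely failure is loss of mono-selectivity, that is a second olefination of anion 7, together with incomplete conversion of the sparingly soluble, charge-deactivated pyrrolide 6. The two formyl groups are told apart only by the electronic change that the first olefination brings about, and aggregation of the sodium salt can slow the first addition to the rate of the second.

Fallback: the chain is attached before the second formyl group exists. The fallback sets out from ylide 5 (generated from 3 as in step 2) and returns to the route at 9, bypassing 8. Purchased 1H-pyrrole-2-carbaldehyde F1 is deprotonated with NaH and olefinated with 5 to 2-[(Z)-nonadec-1-en-1-yl]-1H-pyrrole F2; with only one formyl group present, over-reaction is impossible. Hydrogenation over Pd/C in EtOAc then gives 2-nonadecyl-1H-pyrrole F3. Vilsmeier–Haack formylation (POCl3, DMF, 0 °C → rt) attacks the free α-position of F3 and gives N,N-dimethyl-1-(5-nonadecyl-1H-pyrrol-2-yl)methaniminium chloride F4. Hydrolysis of F4 with aqueous NaOAc should deliver 9. This costs one step more, and the regiochemistry then rests on the α-selectivity of electrophilic substitution rather than on symmetry.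

**Step 3.** The most likely failure is over-reduction: hydrogenolysis of the formyl group by way of the carbinol, or partial saturation of the ring, on prolonged exposure to the catalyst. The opposite failure, stalling through poisoning of the palladium surface by phosphorus residues from step 2, is also possible.

Fallback: a metal-free, concerted transfer of hydrogen that cannot hydrogenolyse C–O bonds. It sets out from 8 and returns at 9. Diimide is generated from dipotassium azodicarboxylate (KO2CN=NCO2K) and AcOH in MeOH/THF at rt. This source contains no hydrazide that could condense with the formyl group, and the non-polar C=C bond is reduced in preference to the polarised C=O bond. The fallback makes no new compound (F0).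

**Step 1.** The most likely failure is incomplete quaternisation, with water and unreacted phosphine retained in a waxy, poorly crystalline salt. This would falsify the base stoichiometry of step 2 and partly quench the ylide.

Fallback: the electrophile is changed. It sets out from 1 and returns to the route at 5. Finkelstein exchange (NaI, acetone, reflux) converts 1 into 1-iodooctadecane F5. F5 quaternises 2 faster and should give the better-crystallising octadecyltriphenylphosphonium iodide F6. Deprotonation of F6 with NaN(SiMe3)2 gives the same ylide 5.

## Further compounds

F1 | step 2 | 1H-pyrrole-2-carbaldehyde | O=Cc1ccc[nH]1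
F2 | step 2 | 2-[(Z)-nonadec-1-en-1-yl]-1H-pyrrole | CCCCCCCCCCCCCCCCC/C=C\c1ccc[nH]1
F3 | step 2 | 2-nonadecyl-1H-pyrrole | CCCCCCCCCCCCCCCCCCCc1ccc[nH]1
F4 | step 2 | N,N-dimethyl-1-(5-nonadecyl-1H-pyrrol-2-yl)methaniminium chloride | CCCCCCCCCCCCCCCCCCCc1ccc(C=[N+](C)C)[nH]1.[Cl-]
F0 | step 3 | none | none
F5 | step 1 | 1-iodooctadecane | CCCCCCCCCCCCCCCCCCI
F6 | step 1 | octadecyltriphenylphosphonium iodide | CCCCCCCCCCCCCCCCCC[P+](c1ccccc1)(c1ccccc1)c1ccccc1.[I-]
A1 | alternative 1 | methyl 2-{[(E)-1-phenyldocos-1-en-3-yl]amino}but-3-enoate 4-methylbenzenesulfonate (racemic, the diastereomer leading to the cis ring drawn) | COC(=O)[C@H](C=C)N[C@@H](CCCCCCCCCCCCCCCCCCC)/C=C/c1ccccc1.Cc1ccc(cc1)S(=O)(=O)O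
A2 | alternative 1 | methyl cis-5-nonadecyl-2,5-dihydro-1H-pyrrole-2-carboxylate (racemic, one enantiomer drawn) | COC(=O)[C@@H]1C=C[C@H](CCCCCCCCCCCCCCCCCCC)N1
A3 | alternative 1 | methyl 5-nonadecyl-1H-pyrrole-2-carboxylate | CCCCCCCCCCCCCCCCCCCc1ccc(C(=O)OC)[nH]1
A4 | alternative 2 | ethyl (2Z,4E)-2-azidotetracosa-2,4-dienoate | CCOC(=O)/C(N=[N+]=[N-])=C/C=C/CCCCCCCCCCCCCCCCCCC
A5 | alternative 2 | ethyl 5-nonadecyl-1H-pyrrole-2-carboxylate | CCCCCCCCCCCCCCCCCCCc1ccc(C(=O)OCC)[nH]1
A6 | alternative 2 | ethyl azidoacetate | CCOC(=O)CN=[N+]=[N-]
A7 | alternative 2 | (E)-docos-2-enal | CCCCCCCCCCCCCCCCCCC/C=C/C=O
A8 | alternative 3 | icosanal | CCCCCCCCCCCCCCCCCCCC=O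
A9 | alternative 3 | glycine methyl ester | COC(=O)CN
A10 | alternative 3 | (E)-1,2-bis(phenylsulfonyl)ethene | O=S(=O)(/C=C/S(=O)(=O)c1ccccc1)c1ccccc1
A11 | alternative 3 | methyl 2,5-cis-5-nonadecyl-3,4-trans-bis(phenylsulfonyl)pyrrolidine-2-carboxylate (racemic, one enantiomer drawn) | COC(=O)[C@@H]1[C@@H](S(=O)(=O)c2ccccc2)[C@H](S(=O)(=O)c2ccccc2)[C@H](CCCCCCCCCCCCCCCCCCC)N1
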